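(The earlier runs and the new flask stem from a simulated flask on assumed constants; scatter was added.)

Stop the flask near the crossing rather than run the full 8.0 min, as your hunch has it. In the delta run, target falls from 15.0% at 4.00 min to 7.8% at 10.0 min.

| flask | electrophile | nucleophile | remark | time |
|---|---|---|---|---|
| beta | 0.10 M | 0.158 M (fed, over 50 s) | run made earlier; the fed solution adds 0.25 times the starting volume |  |
| delta | 0.22 M | 0.158 M (fed, over 50 s) | run made earlier; the fed solution adds 0.25 times the starting volume |  |
| flask | 0.15 M | 0.158 M (fed, over 50 s) | the fed solution adds 0.25 times the starting volume | 8.0 min |

| run | time / min | target / % | electrophile / % |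
|---|---|---|---|
| beta | 1.00 | 11.0 | 87.1 |
| beta | 1.50 | 18.0 | 77.6 |
| beta | 2.50 | 25.8 | 63.3 |
| beta | 4.00 | 31.1 | 48.7 |
| beta | 6.00 | 34.0 | 33.7 |
| beta | 10.0 | 34.8 | 19.0 |
| delta | 1.00 | 8.8 | 87.2 |
| delta | 1.50 | 12.7 | 79.6 |
| delta | 2.50 | 14.8 | 67.4 |
| delta | 4.00 | 15.0 | 56.1 |
| delta | 6.00 | 11.9 | 47.0 |
| delta | 10.0 | 7.8 | 37.2 |

(each reading ± 0.5 percentage points)

- percent here means electrophile units held: one side product counts as two
- amounts are per litre of the starting volume; all of the dose is in the solution fed
- the earlier runs were read with a standard deviation of 0.5 percentage points
- candidate steps: electrophile + nucleophile -> acid set free + target; nucleophile + acid set free <-> protonated nucleophile; electrophile + target -> side product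

- the moment within 8.0 min at which there is most target
- the amount of target, in percent of the electrophile charged, at that time
- earliest time at which at least nineteen twentieths of that best amount are there, in min
- latest time at which they still are, in min

The main step makes target from electrophile and nucleophile. The side step burns target with electrophile. Both rates carry c(electrophile), so it cancels, and in these isothermal flasks target peaks if c(target)/c(nucleophile), counting free nucleophile, reaches a fixed value. I call this value the crossing ratio, the selectivity factor of main over side step.

I read it from the beta run between 4.00 min and 6.00 min. Electrophile falls by 15 percentage points and target rises by 2.9 points. The first is main plus side and the second is main minus side, so main over side is 1.48. I take two nucleophiles per main event, so free nucleophile averages 0.0667 M per starting volume, beside target at 0.0326 M. The crossing ratio is then 0.722, a reading that carries the scatter.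

The forecast, holding that “each target formed costs two nucleophiles”, gives 23.1% at 4.5 min, with the window from 3.1 min to 7.1 min. My own reckoning adds one thing: at the forecast's peak in the flask, free nucleophile should stand at 0.0480 M per starting volume, which is 30.4% of its charge.

    electrophile + nucleophile → acid set free + target (k = 0.0310 L mol⁻¹ s⁻¹)
    nucleophile + acid set free ⇌ protonated nucleophile, settled at all times (K = 5500 L mol⁻¹)
    electrophile + target → side product (k = 0.0420 L mol⁻¹ s⁻¹)

The flask gives 23.2% at 4.33 min, with the window from 2.90 min to 6.63 min, and the forecast stands within its margins. Target climbs from 8.07% at 0.833 min to that best, where nucleophile is 29.8% of its charge, the ratio is 0.738, and acid set free, 2.14 × 10⁻⁴ M, stands far below protonated nucleophile, 0.0443 M. Then the side product grows to 47.3% by 8.00 min, while target slips to 20.9%. In the neighbour flask with 0.037 M of electrophile, the ratio at 8.00 min is 0.216, lower than the crossing ratio, and target stands at 61.5% against a best of 61.5%.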